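## Analysis of the target

Target 14 is a biflavonoid in which a flavanone (rings A, C and B, the naringenin skeleton) is bonded through C3 to C3'' of a flavone (the apigenin skeleton). The two halves differ only by the two hydrogens at C2''/C3''. The only stereocentres are C2 (S) and C3 (R) of the flavanone ring C; they are vicinal, and the 4-hydroxyphenyl group at C2 and the chromonyl group at C3 are trans. C3 lies α to the C4 carbonyl and can epimerise by enolisation. C2 is a benzylic ether carbon para to a free phenol and loses its configuration whenever ring C opens (retro-oxa-Michael or quinone methide formation), which base promotes. Six free phenols make the late intermediates sensitive to oxidants and restrict the end of the route to neutral or mildly acidic conditions. The difficulty lies in the congested C3–C3'' bond between an sp3 and an sp2 carbon that are both α to a carbonyl, and in fixing C2 absolutely although nothing else in the molecule is chiral. The route rests on the fact that C3 and C3'' are the α-carbons of two chalcone-type C6–C3–C6 units, each conjugated through its ring B to a 4'-hydroxyl, the arrangement that couples 8–8 in lignans. A C2-symmetric 3,3''-biflavanone with both 4'-hydroxyls free is therefore a latent symmetrical precursor of 14.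

## Retrosynthetic reasoning

14 is first simplified to tetrabenzyl ether 13 by cutting the four benzyl–oxygen bonds at O5, O7, O5'' and O7''. These oxygens must be masked from the start, because each ring A may offer only one free hydroxyl (the later O1) next to its carbonyl. Benzyl ethers survive base, acid and oxidants and are removed last under neutral reducing conditions that respect the base-labile C2 centre. The two 4'-hydroxyls are left free on purpose, since they drive both oxidative steps. The forward reaction must cleave four aryl benzyl ethers without reducing the chromone double bond or the benzylic C2–O1 bond.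

13 is traced back to the C2-symmetric biflavanone 11 by adding two hydrogens across C2''=C3''. No bond is cut, but the two halves become identical, so the dimer can come from one monomer. A C2 axis exchanges the two flavanone units of 11, so removal of H2 and H3 from either unit gives the same compound; only the extent of oxidation needs control. In the forward direction a hydride acceptor uses the free 4'-hydroxyl: hydride loss from C2'' leads to quinone methide 12, which aromatises to the chromone. A following acid equilibration at C3 makes the step stereoconvergent, because the oxidised unit loses both its stereocentres and the remaining unit needs only a correct C2.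

11 is cut at three bonds: O1–C2, O1''–C2'' and C3–C3''. Each C2 is a benzylic carbon para to a free hydroxyl, that is, the methide carbon of a para-quinone methide, which leads to bis-quinone methide 10. The C3–C3'' bond of 10 joins two carbons that are α to a carbonyl and conjugated through ring B to the phenolic oxygen, the positions that carry spin in a 4-hydroxystyryl-type phenoxyl radical. Cutting it gives two radicals 9 and hence two molecules of chalcone 8. Three skeletal bonds, two rings and all four stereocentres of 11 thus derive from one achiral monomer. The forward reaction must oxidise only the 4-hydroxyl of 8, join two radicals 9 at their α-carbons rather than at ring B or at oxygen, and close both rings C by oxygen attack on the methide carbons under a chiral phosphoric acid so that C2 and C2'' receive the same configuration.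

8 is disconnected at the Cα=Cβ double bond, an aldol condensation retron, into methyl ketone 3 and an aromatic aldehyde. A free para-phenoxide would deactivate the aldehyde under the basic condensation conditions, so the aldehyde is used as its methoxymethyl ether 5. Protected chalcone 7, formed through aldol adduct 6, is then the direct precursor of 8. The acetal is orthogonal to the benzyl ethers and is removed by mild acid.

3 comes from 1 and two equivalents of 2 by cutting two benzyl–oxygen bonds. The hydroxyl that must stay free is the one hydrogen-bonded to the acetyl group, so the differentiation costs no extra step. 5 comes from 4 by O-alkylation.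

## Alternatives that were turned down

Alternative 1: Ring C is cut at C2–C3 and at O1–C8a, giving an aromatic aldehyde (the future C2 and O1) and an oxygenated diene that already carries the flavone on the carbon that becomes C3; ring A is absent and is added later. The forward key step is a hetero-Diels–Alder cycloaddition under Ti(OiPr)4 and the 1,1'-bi-2-naphthol antipode that sets the 2S centre, followed by acid, to give dihydropyranone A1, (2S,3R)-2-(4-benzyloxyphenyl)-3-[5,7-bis(benzyloxy)-2-(4-benzyloxyphenyl)-4-oxochromen-3-yl]-2,3-dihydropyran-4-one.
- For: the reaction type is well established for aldehydes and siloxydienes, the configuration at C2 comes from a proven catalyst class, and the C3–C3'' bond is not made under uncertain regiochemistry. On enantiocontrol this alternative is stronger than the chosen route.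
- Against: A1 is still two rings short of the target half. The 5,7-dioxygenated benzene ring A would have to be annulated onto the C4a=C8a enol ether double bond in a multistep arene construction. This would be done on an intermediate whose C3–H is α to a ketone and attached to a chromone, and whose C2–O bond is allylic and benzylic. A diene with a bulky, electron-poor chromonyl group at its reacting terminus is a poor partner, and the cis/trans outcome is open.
- Comparison: the chosen route starts from the ready-made ring A of 1 and closes both rings C in one step. In place of the stronger stereochemical precedent it offers a seven-step sequence.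

Alternative 2: Ring C is cut at C3–C4, so C4 is an aldehyde in the precursor and C3 is the β-carbon of an enone tethered through the C2–O1 aryl ether; C2 is installed beforehand. The forward key step is an intramolecular Stetter reaction with a triazolium-derived N-heterocyclic carbene, giving A2, (2S,3R)-5,7-bis(benzyloxy)-2-(4-benzyloxyphenyl)-3-[2-(2-methoxymethoxy-4,6-bis(benzyloxy)phenyl)-2-oxoethyl]chroman-4-one.
- For: chroman-4-one formation by this reaction is among the best-documented carbene-catalysed processes. C2 is fixed in the substrate, and there is no regiochemical ambiguity. On both points it is stronger than the chosen route.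
- Against: the substrate is an enantiopure secondary benzylic, allylic aryl ether of a hindered 2,4,6-trioxygenated salicylaldehyde; etherification at such a carbon invites ionisation and allylic transposition, hence loss of configuration. The precedent is for unsubstituted O–CH2 tethers. Here a substituted tether and a doubly ortho-substituted, electron-rich aldehyde slow both acyl anion formation and conjugate addition, and the C3 configuration rests on substrate control. A2 carries only a phenacyl arm, so the second heterocycle still requires aroylation of the methylene, unmasking of the phenol and cyclodehydration, under conditions that threaten C3 and C2.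
- Comparison: the sequence would be at least twice as long. The chosen route delivers both heterocycles and the C3–C3'' bond in one operation.

Alternative 3: Only O1–C2 is cut; the C3–C3'' bond and the complete flavone are already present in a dihydrochalcone-type precursor with a 4-hydroxybenzyl group on its α-carbon. The forward key step is Ag2O oxidation of that group to the para-quinone methide, then 6-exo addition of the ring A hydroxyl under a chiral phosphoric acid to give A3, (2S,3R)-5,7-bis(benzyloxy)-3-[5,7-bis(benzyloxy)-2-(4-benzyloxyphenyl)-4-oxo-4H-chromen-3-yl]-2-(4-hydroxyphenyl)chroman-4-one.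
- For: it uses the same closure as the chosen route but only once. The C3–C3'' bond is secured beforehand by polar chemistry, so no radical coupling regiochemistry and no statistical mono-dehydrogenation arise. Oxidation of 4-alkylphenols to quinone methides by Ag2O is well known. On reliability of the key step this alternative is clearly stronger.
- Against: the precursor is an α-(flavon-3-yl) ketone with a 4-hydroxybenzyl branch and two selectively free hydroxyls among five benzyl ethers. It needs a long linear preparation, probably more than double the length of the chosen route. Its α-stereocentre is racemic and epimerisable, so the catalyst must set C2 regardless of C3, with equilibration afterwards. The enantiocontrol is as unproven as in the chosen route, and the acid cannot coexist with Ag2O either.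
- Comparison: the chosen route runs the same closure twice, forms the C3–C3'' bond in the same flask and reaches its precursor in four steps. The price is the regiochemical risk of the radical coupling.

Key step: step 5

Assumption: the sense of induction of the phosphoric acid on this new substrate class cannot be predicted. The route is written with the (R)-acid on the assumption that it gives the 2S,2''S series; the (S)-acid would be used if the induction proved opposite.

## Route

Step 1
Reactants: 1 2,4,6-trihydroxyacetophenone; 2 benzyl bromide (2.05 equiv)
Product: 3 1-[2-hydroxy-4,6-bis(benzyloxy)phenyl]ethanone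
Conditions: K2CO3 (2.2 equiv), DMF, 25 → 50 °C
Reagents that add atoms: none
Why: Williamson ether synthesis; the 4-hydroxyl and one ortho hydroxyl are alkylated, while the remaining ortho hydroxyl is hydrogen-bonded to the acetyl oxygen, is the least nucleophilic, and stays free when the halide is limited to two equivalents.

Step 2
Reactants: 4 4-hydroxybenzaldehyde
Product: 5 4-(methoxymethoxy)benzaldehyde
Conditions: MOMCl, iPr2NEt, CH2Cl2, 0 °C → rt
Reagents that add atoms: chloromethyl methyl ether, COCCl
Why: O-alkylation of the phenol with an α-chloro ether; the acetal masks the phenol so that no deactivating phenoxide forms in step 3.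

Step 3
Reactants: 3 1-[2-hydroxy-4,6-bis(benzyloxy)phenyl]ethanone; 5 4-(methoxymethoxy)benzaldehyde
Product: 7 (E)-1-[2-hydroxy-4,6-bis(benzyloxy)phenyl]-3-[4-(methoxymethoxy)phenyl]prop-2-en-1-one, via aldol adduct 6 (not isolated)
Conditions: KOH (50% aq), EtOH/THF, rt
Reagents that add atoms: none
Why: Claisen–Schmidt condensation; the enolate of 3 adds to the non-enolisable aldehyde 5 and adduct 6 loses water by E1cB to the conjugated E-enone; benzyl and methoxymethyl ethers are inert to hydroxide.

Step 4
Reactants: 7 (E)-1-[2-hydroxy-4,6-bis(benzyloxy)phenyl]-3-[4-(methoxymethoxy)phenyl]prop-2-en-1-one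
Product: 8 (E)-1-[2-hydroxy-4,6-bis(benzyloxy)phenyl]-3-(4-hydroxyphenyl)prop-2-en-1-one
Conditions: HCl (3 M aq), MeOH/THF, 50 °C
Reagents that add atoms: none
Why: acid-catalysed cleavage of the methoxymethyl acetal; benzyl ethers and the enone are stable, and the hydrogen-bonded ring A hydroxyl adds to the enone only slowly under these conditions, so the open chalcone is kept.

Step 5
Reactants: 8 (E)-1-[2-hydroxy-4,6-bis(benzyloxy)phenyl]-3-(4-hydroxyphenyl)prop-2-en-1-one (two molecules)
Product: 11 (2S,3R,2''S,3''R)-5,7,5'',7''-tetrakis(benzyloxy)-4',4'''-dihydroxy-3,3''-biflavanone, via phenoxyl radical 9 (not isolated), via bis-quinone methide 10 (not isolated)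
Conditions: Ag2O (1.0 equiv), 4 Å MS, CH2Cl2, −20 °C, dark; cold filtration through Celite; then (R)-3,3'-bis(2,4,6-triisopropylphenyl)-1,1'-binaphthyl-2,2'-diyl hydrogen phosphate (10 mol%), 4 Å MS, CH2Cl2/toluene, −40 → 0 °C
Reagents that add atoms: none
Why: Proposed new method: Ag2O (monovalent silver, reduced to silver metal) takes one electron and one proton from the acidic, non-chelated 4-hydroxyl of 8, the hydrogen-bonded ring A hydroxyl being a much poorer hydrogen donor, and gives radical 9, whose spin reaches the α-carbon through ring B and the enone; combination of two radicals at their α-carbons forms C3–C3'' and leaves bis-quinone methide 10. The closest known reaction types are the oxidative 8–8 dehydrodimerisation of 4-hydroxycinnamyl phenols with internal trapping of both quinone methides, and chiral phosphoric acid catalysed 1,6-additions to para-quinone methides; neither has been shown on a 4-hydroxychalcone, nor have the two been combined. The silver solids are removed before the acid is added, because Ag2O would convert the phosphoric acid into its silver salt and could re-oxidise the phenols of the product; the sieves take up the water formed. Each ring C then closes by a 6-exo-trig oxa-1,6-addition of the ring A hydroxyl to its methide carbon (O1–C2 and O1''–C2''), which restores aromatic ring B and the 4'-hydroxyl. C2 and C2'' are set by the catalyst, which is expected to bind the quinone methide carbonyl through P–OH and the attacking hydroxyl through P=O and so to deliver oxygen to the same face of both methides, giving the homochiral, C2-symmetric series. C3 and C3'' arise in the radical combination without catalyst control; each closing ring should prefer the trans-diequatorial arrangement, and because both centres are α to a ketone and one unit is dehydrogenated in step 6, material that is cis at C3 converges there on the same compound. The step needs α–α coupling to win over coupling at ring B carbons or at oxygen, which rests on the spin density at the carbonyl-flanked α-carbon and is not assured; ring B lacks an activating group, so aryl attack on the methide is unlikely. It also needs ring closure to outrun tautomerisation of 10 to an aromatic open dimer and a slow uncatalysed closure, which the hydrogen-bonded, weakly nucleophilic ring A hydroxyl should provide.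

Step 6
Reactants: 11 (2S,3R,2''S,3''R)-5,7,5'',7''-tetrakis(benzyloxy)-4',4'''-dihydroxy-3,3''-biflavanone
Product: 13 (2S,3R)-5,7-bis(benzyloxy)-3-[5,7-bis(benzyloxy)-2-(4-hydroxyphenyl)-4-oxo-4H-chromen-3-yl]-2-(4-hydroxyphenyl)chroman-4-one, via quinone methide 12 (not isolated)
Conditions: DDQ (1.0 equiv), 1,4-dioxane, 40 °C; then TsOH·H2O (0.2 equiv), 40 °C
Reagents that add atoms: none
Why: DDQ dehydrogenation of a flavanone to a flavone, here assisted by the free 4'''-hydroxyl: hydride loss from C2'' gives quinone methide 12, which loses H3'' and aromatises to the chromone; the C2 axis makes both units equivalent, and one equivalent of oxidant holds back the second dehydrogenation. The acid then equilibrates C3 by enolisation to the trans-diequatorial arrangement relative to the untouched C2, so C3 epimers carried from step 5 converge on 13.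

Step 7
Reactants: 13 (2S,3R)-5,7-bis(benzyloxy)-3-[5,7-bis(benzyloxy)-2-(4-hydroxyphenyl)-4-oxo-4H-chromen-3-yl]-2-(4-hydroxyphenyl)chroman-4-one
Product: 14 (2S,3R)-5,7-dihydroxy-3-[5,7-dihydroxy-2-(4-hydroxyphenyl)-4-oxo-4H-chromen-3-yl]-2-(4-hydroxyphenyl)chroman-4-one
Conditions: H2 (1 atm), 10% Pd/C, EtOAc/MeOH, rt
Reagents that add atoms: none
Why: catalytic hydrogenolysis of the four aryl benzyl ethers; the tetrasubstituted chromone double bond and the aryl ketones should not be reduced at one atmosphere and room temperature, and the neutral medium leaves C2 and C3 untouched.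

## Compound list

1 | 2,4,6-trihydroxyacetophenone | CC(=O)c1c(O)cc(O)cc1O | starting material
2 | benzyl bromide | BrCc1ccccc1 | starting material
3 | 1-[2-hydroxy-4,6-bis(benzyloxy)phenyl]ethanone | CC(=O)c1c(O)cc(OCc2ccccc2)cc1OCc1ccccc1 | intermediate
4 | 4-hydroxybenzaldehyde | O=Cc1ccc(O)cc1 | starting material
5 | 4-(methoxymethoxy)benzaldehyde | COCOc1ccc(C=O)cc1 | intermediate
6 | 3-hydroxy-1-[2-hydroxy-4,6-bis(benzyloxy)phenyl]-3-[4-(methoxymethoxy)phenyl]propan-1-one (racemic aldol adduct) | COCOc1ccc(cc1)C(O)CC(=O)c1c(O)cc(OCc2ccccc2)cc1OCc1ccccc1 | intermediate
7 | (E)-1-[2-hydroxy-4,6-bis(benzyloxy)phenyl]-3-[4-(methoxymethoxy)phenyl]prop-2-en-1-one | COCOc1ccc(/C=C/C(=O)c2c(O)cc(OCc3ccccc3)cc2OCc2ccccc2)cc1 | intermediate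
8 | (E)-1-[2-hydroxy-4,6-bis(benzyloxy)phenyl]-3-(4-hydroxyphenyl)prop-2-en-1-one | O=C(/C=C/c1ccc(O)cc1)c1c(O)cc(OCc2ccccc2)cc1OCc1ccccc1 | intermediate
9 | 4-{(E)-3-[2-hydroxy-4,6-bis(benzyloxy)phenyl]-3-oxoprop-1-enyl}phenoxyl radical | [O]c1ccc(/C=C/C(=O)c2c(O)cc(OCc3ccccc3)cc2OCc2ccccc2)cc1 | intermediate
10 | 1,4-bis[2-hydroxy-4,6-bis(benzyloxy)phenyl]-2,3-bis[(4-oxocyclohexa-2,5-dien-1-ylidene)methyl]butane-1,4-dione (bis-quinone methide, mixture of diastereomers at the two central carbons) | O=C1C=CC(=CC(C(=O)c2c(O)cc(OCc3ccccc3)cc2OCc2ccccc2)C(C=C2C=CC(=O)C=C2)C(=O)c2c(O)cc(OCc3ccccc3)cc2OCc2ccccc2)C=C1 | intermediate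
11 | (2S,3R,2''S,3''R)-5,7,5'',7''-tetrakis(benzyloxy)-4',4'''-dihydroxy-3,3''-biflavanone | O=C1c2c(OCc3ccccc3)cc(OCc3ccccc3)cc2O[C@H](c2ccc(O)cc2)[C@H]1[C@H]1C(=O)c2c(OCc3ccccc3)cc(OCc3ccccc3)cc2O[C@@H]1c1ccc(O)cc1 | intermediate
12 | (2S,3R)-5,7-bis(benzyloxy)-3-[(3R)-5,7-bis(benzyloxy)-4-oxo-2-(4-oxocyclohexa-2,5-dien-1-ylidene)chroman-3-yl]-2-(4-hydroxyphenyl)chroman-4-one | O=C1c2c(OCc3ccccc3)cc(OCc3ccccc3)cc2O[C@H](c2ccc(O)cc2)[C@H]1[C@H]1C(=O)c2c(OCc3ccccc3)cc(OCc3ccccc3)cc2OC1=C1C=CC(=O)C=C1 | intermediate
13 | (2S,3R)-5,7-bis(benzyloxy)-3-[5,7-bis(benzyloxy)-2-(4-hydroxyphenyl)-4-oxo-4H-chromen-3-yl]-2-(4-hydroxyphenyl)chroman-4-one | O=C1c2c(OCc3ccccc3)cc(OCc3ccccc3)cc2O[C@H](c2ccc(O)cc2)[C@H]1c1c(-c2ccc(O)cc2)oc2cc(OCc3ccccc3)cc(OCc3ccccc3)c2c1=O | intermediate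
14 | (2S,3R)-5,7-dihydroxy-3-[5,7-dihydroxy-2-(4-hydroxyphenyl)-4-oxo-4H-chromen-3-yl]-2-(4-hydroxyphenyl)chroman-4-one | O=C1c2c(O)cc(O)cc2O[C@H](c2ccc(O)cc2)[C@H]1c1c(-c2ccc(O)cc2)oc2cc(O)cc(O)c2c1=O | target

## Step count and least certain steps

Total step count: 7. Longest linear sequence: 6 steps (steps 1, 3, 4, 5, 6 and 7; step 2 is a one-step branch).

Step 5 (key step). The most likely failures are:
- radical combination at the wrong positions, α-carbon to ring B carbon or α-carbon to oxygen, since the positions ortho to the 4-hydroxyl are unsubstituted and such modes normally compete for 4-hydroxycinnamoyl radicals;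
- tautomerisation of the bis-quinone methide to an open, aromatised dimer before the closures;
- poor or mismatched enantiofacial selectivity in the two closures, which would feed heterochiral dimers and lower the enantiopurity after step 6;
- slow oxidation at the low temperature needed to preserve the quinone methides.

The fallback uses known chemistry, sets out from 3 and returns at 11. Ketone 3 is heated with N,N-dimethylformamide dimethyl acetal to give enaminone (E)-3-(dimethylamino)-1-[2-hydroxy-4,6-bis(benzyloxy)phenyl]prop-2-en-1-one F1. HCl in CH2Cl2 cyclises it to 5,7-bis(benzyloxy)chromen-4-one F2. Asymmetric conjugate addition of 4-(methoxymethoxy)phenylboronic acid to F2 is run with Pd(OCOCF3)2 (divalent palladium), NH4PF6 and water in 1,2-dichloroethane at 60 °C. The ligand is the enantiomer of 4-tert-butyl-2-(pyridin-2-yl)-4,5-dihydrooxazole that delivers the 2S product. This gives (2S)-5,7-bis(benzyloxy)-2-[4-(methoxymethoxy)phenyl]chroman-4-one F3. Its lithium enolate (LiN(SiMe3)2, THF, −78 °C) is oxidised with CuCl2 (divalent copper) in an oxidative enolate homocoupling. Each C3 should bond anti to the neighbouring C2 aryl group, and because the monomer is a single enantiomer the trans,trans dimer is the C2-symmetric one, (2S,3R,2''S,3''R)-5,7,5'',7''-tetrakis(benzyloxy)-4',4'''-bis(methoxymethoxy)-3,3''-biflavanone F4. The low temperature is needed to suppress β-elimination of the ring oxygen from the enolate. HCl in MeOH/THF removes both methoxymethyl ethers and returns 11.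

Step 6. The first and the second dehydrogenation are not differentiated, so over-oxidation of the remaining flavanone unit is the main danger. Side oxidation of the free phenols and loss of configuration at C2 by ring opening during the acid stage are further risks.

The fallback moves the desymmetrisation from the irreversible oxidation to a reversible protection; it sets out from 11 and returns at 13. Diol 11 is treated with one equivalent of tert-butyldimethylsilyl chloride and imidazole to give the mono-silyl ether (2S,3R,2''S,3''R)-5,7,5'',7''-tetrakis(benzyloxy)-4'-(tert-butyldimethylsilyloxy)-4'''-hydroxy-3,3''-biflavanone F5. Unreacted and over-silylated material is recycled after desilylation. DDQ at room temperature then oxidises only the unit whose 4'-hydroxyl is free, through the quinone methide pathway. This gives (2S,3R)-5,7-bis(benzyloxy)-3-[5,7-bis(benzyloxy)-2-(4-hydroxyphenyl)-4-oxo-4H-chromen-3-yl]-2-[4-(tert-butyldimethylsilyloxy)phenyl]chroman-4-one F6. HF·pyridine in THF removes the silyl group and gives 13.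

Step 7. Over-reduction is the risk: hydrogenolysis of the benzylic C2–O1 bond, which opens ring C, or saturation of the chromone double bond, together with incomplete cleavage of the hindered 5-O-benzyl groups.

The fallback replaces hydrogenolysis by Lewis-acid dealkylation; it sets out from 13 and gives 14 directly. BCl3 with pentamethylbenzene as cation scavenger in CH2Cl2 at −78 °C cleaves the four benzyl ethers heterolytically under non-reducing, non-basic conditions. No new intermediate is involved.

## Further compounds

F1 | step 5 | (E)-3-(dimethylamino)-1-[2-hydroxy-4,6-bis(benzyloxy)phenyl]prop-2-en-1-one | CN(C)/C=C/C(=O)c1c(O)cc(OCc2ccccc2)cc1OCc1ccccc1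
F2 | step 5 | 5,7-bis(benzyloxy)chromen-4-one | O=c1ccoc2cc(OCc3ccccc3)cc(OCc3ccccc3)c12
F3 | step 5 | (2S)-5,7-bis(benzyloxy)-2-[4-(methoxymethoxy)phenyl]chroman-4-one | O=C1C[C@@H](c2ccc(OCOC)cc2)Oc2cc(OCc3ccccc3)cc(OCc3ccccc3)c12
F4 | step 5 | (2S,3R,2''S,3''R)-5,7,5'',7''-tetrakis(benzyloxy)-4',4'''-bis(methoxymethoxy)-3,3''-biflavanone | O=C1c2c(OCc3ccccc3)cc(OCc3ccccc3)cc2O[C@H](c2ccc(OCOC)cc2)[C@H]1[C@H]1C(=O)c2c(OCc3ccccc3)cc(OCc3ccccc3)cc2O[C@@H]1c1ccc(OCOC)cc1
F5 | step 6 | (2S,3R,2''S,3''R)-5,7,5'',7''-tetrakis(benzyloxy)-4'-(tert-butyldimethylsilyloxy)-4'''-hydroxy-3,3''-biflavanone | O=C1c2c(OCc3ccccc3)cc(OCc3ccccc3)cc2O[C@H](c2ccc(O[Si](C)(C)C(C)(C)C)cc2)[C@H]1[C@H]1C(=O)c2c(OCc3ccccc3)cc(OCc3ccccc3)cc2O[C@@H]1c1ccc(O)cc1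
F6 | step 6 | (2S,3R)-5,7-bis(benzyloxy)-3-[5,7-bis(benzyloxy)-2-(4-hydroxyphenyl)-4-oxo-4H-chromen-3-yl]-2-[4-(tert-butyldimethylsilyloxy)phenyl]chroman-4-one | O=C1c2c(OCc3ccccc3)cc(OCc3ccccc3)cc2O[C@H](c2ccc(O[Si](C)(C)C(C)(C)C)cc2)[C@H]1c1c(-c2ccc(O)cc2)oc2cc(OCc3ccccc3)cc(OCc3ccccc3)c2c1=O
F0 | step 7 | none | none
A1 | alternative 1 | (2S,3R)-2-(4-benzyloxyphenyl)-3-[5,7-bis(benzyloxy)-2-(4-benzyloxyphenyl)-4-oxochromen-3-yl]-2,3-dihydropyran-4-one | O=C1C=CO[C@H](c2ccc(OCc3ccccc3)cc2)[C@H]1c4c(-c5ccc(OCc6ccccc6)cc5)oc5cc(OCc6ccccc6)cc(OCc6ccccc6)c5c4=O
A2 | alternative 2 | (2S,3R)-5,7-bis(benzyloxy)-2-(4-benzyloxyphenyl)-3-[2-(2-methoxymethoxy-4,6-bis(benzyloxy)phenyl)-2-oxoethyl]chroman-4-one | O=C1c2c(OCc3ccccc3)cc(OCc3ccccc3)cc2O[C@H](c2ccc(OCc3ccccc3)cc2)[C@H]1CC(=O)c1c(OCOC)cc(OCc3ccccc3)cc1OCc1ccccc1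
A3 | alternative 3 | (2S,3R)-5,7-bis(benzyloxy)-3-[5,7-bis(benzyloxy)-2-(4-benzyloxyphenyl)-4-oxo-4H-chromen-3-yl]-2-(4-hydroxyphenyl)chroman-4-one | O=C1c2c(OCc3ccccc3)cc(OCc3ccccc3)cc2O[C@H](c2ccc(O)cc2)[C@H]1c4c(-c5ccc(OCc6ccccc6)cc5)oc5cc(OCc6ccccc6)cc(OCc6ccccc6)c5c4=O
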